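The dihydropyranone core is disconnected at O1–C6. Its ring atoms O1–C2(H)–C3(=O)–C4–C5–C6 map onto an oxidised 2-furylcarbinol: furan C2–C5 become C3–C6 and the carbinol carbon becomes C2. An Achmatowicz ring expansion therefore turns a 2,4-disubstituted furan into the pyranone in one operation, closing the ring, creating the C3 ketone and carrying the carbinol configuration into C2 with both side chains already attached. The precursor is an (S)-furylcarbinol bearing the complete E-enoate diester arm on the carbinol carbon and the silyl-protected (4R,5S)-hexenyl chain at furan C4. The C4 enol is installed afterwards by epoxidation and acid isomerisation.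

Key step: step 12

Remark: the target is taken as the C4-enol (diosphenol) tautomer of the ring 3,4-dione exactly as drawn, and the (S,S) aldol catalyst in step 9 is specified on the premise that the (R,R) series delivers the nucleophile to the Re face of aryl aldehydes (Si-face attack is needed for the (S)-carbinol); the sense is to be confirmed by MTPA-ester analysis of 19 on the first run.

Step 1
Reactants: 1 ethyl (3S)-3-hydroxybutanoate
Product: 3 ethyl (2S,3S)-3-hydroxy-2-methylbutanoate, via dilithium alkoxide enolate 2 (not isolated)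
Conditions: LDA (2.2 equiv, commercial solution), THF, −50 → −20 °C; MeI, DMPU, −78 → 0 °C; AcOH quench
Reagents that add atoms: iodomethane, CI
Why: Fráter–Seebach alkylation, in which the chelated dianion 2 is methylated on the face away from the C3 methyl group, so the new C2 centre is set anti to the existing carbinol (2S,3S).

Step 2
Reactants: 3 ethyl (2S,3S)-3-hydroxy-2-methylbutanoate
Product: 4 ethyl (2S,3S)-3-[(tert-butyldimethylsilyl)oxy]-2-methylbutanoate
Conditions: TBSCl, imidazole, DMF, rt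
Reagents that add atoms: tert-butyldimethylsilyl chloride, CC(C)(C)[Si](C)(C)Cl
Why: Standard imidazole-promoted silylation of a secondary alcohol; the silyl ether keeps this hydroxyl out of the organometallic, Lewis-acid and oxidation steps and is removed by the final acid.

Step 3
Reactants: 4 ethyl (2S,3S)-3-[(tert-butyldimethylsilyl)oxy]-2-methylbutanoate; 5 triethyl phosphonoacetate
Product: 7 ethyl (2E,4R,5S)-5-[(tert-butyldimethylsilyl)oxy]-4-methylhex-2-enoate, via aldehyde 6 (not isolated)
Conditions: DIBAL-H (1.1 equiv), CH2Cl2, −78 °C; then 5/NaH (premixed in THF), −78 °C → rt; Rochelle salt work-up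
Reagents that add atoms: none
Why: Tandem DIBAL-H reduction/Horner–Wadsworth–Emmons olefination, in which the aluminium hemiacetal releases aldehyde 6 only as the phosphonate anion traps it, so the α-stereocentre is not epimerised and the stabilised phosphonate gives the E-enoate.

Step 4
Reactants: 7 ethyl (2E,4R,5S)-5-[(tert-butyldimethylsilyl)oxy]-4-methylhex-2-enoate
Product: 8 (2E,4R,5S)-5-[(tert-butyldimethylsilyl)oxy]-4-methylhex-2-en-1-ol
Conditions: DIBAL-H (2.5 equiv), CH2Cl2, −78 °C; Rochelle salt work-up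
Reagents that add atoms: none
Why: 1,2-Reduction of an enoate by DIBAL-H at low temperature gives the allylic alcohol without touching the alkene geometry or the silyl ether.

Step 5
Reactants: 8 (2E,4R,5S)-5-[(tert-butyldimethylsilyl)oxy]-4-methylhex-2-en-1-ol
Product: 9 (2E,4R,5S)-1-bromo-5-[(tert-butyldimethylsilyl)oxy]-4-methylhex-2-ene
Conditions: CBr4, PPh3, 2,6-lutidine (cat.), CH2Cl2, −20 → 0 °C
Reagents that add atoms: carbon tetrabromide, BrC(Br)(Br)Br
Why: Appel bromination, in which bromide displaces the primary oxyphosphonium by SN2 without allylic transposition under cold, buffered conditions.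

Step 6
Reactants: 10 4-bromo-2-furaldehyde
Product: 11 4-bromo-2-(diethoxymethyl)furan
Conditions: HC(OEt)3, EtOH, p-TsOH·H2O (cat.), rt; Et3N quench
Reagents that add atoms: triethyl orthoformate, CCOC(OCC)OCC
Why: Acid-catalysed acetalisation with the orthoformate as ethoxy donor and water scavenger masks the aldehyde for the metalation that follows.

Step 7
Reactants: 11 4-bromo-2-(diethoxymethyl)furan; 9 (2E,4R,5S)-1-bromo-5-[(tert-butyldimethylsilyl)oxy]-4-methylhex-2-ene
Product: 15 4-[(2E,4R,5S)-5-[(tert-butyldimethylsilyl)oxy]-4-methylhex-2-en-1-yl]furan-2-carbaldehyde, via furyllithium 12 (not isolated), via furylzinc chloride 13 (not isolated), via coupled diethyl acetal 14 (not isolated)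
Conditions: n-BuLi, THF, −78 °C; ZnCl2 (THF), −78 → 0 °C; 9, Pd(PPh3)4 (3 mol%), 0 °C → rt; then 1 M aq. HCl, THF, 0 °C
Reagents that add atoms: water, O
Why: Bromine–lithium exchange at −78 °C (cold enough to stop lithium migrating to the furan α-position), transmetalation to zinc and Negishi-type Pd-catalysed allylation through a π-allyl complex join furan C4 to the unhindered allyl terminus with the E-alkene retained; dilute acid then hydrolyses the diethyl acetal while the secondary silyl ether survives.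

Step 8
Reactants: 16 ethyl 3-methylbut-2-enoate
Product: 18 tert-butyl[(1-ethoxy-3-methylbuta-1,3-dien-1-yl)oxy]dimethylsilane, via lithium dienolate 17 (not isolated)
Conditions: LDA (commercial solution), THF, −78 °C; TBSCl, DMPU, −78 °C → rt; distillation
Reagents that add atoms: tert-butyldimethylsilyl chloride, CC(C)(C)[Si](C)(C)Cl
Why: Kinetic γ-deprotonation of the senecioate and O-silylation of the extended enolate give the silyl dienol ether; the ketene-acetal geometry is inconsequential because no stereocentre derives from it.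

Step 9
Reactants: 15 4-[(2E,4R,5S)-5-[(tert-butyldimethylsilyl)oxy]-4-methylhex-2-en-1-yl]furan-2-carbaldehyde; 18 tert-butyl[(1-ethoxy-3-methylbuta-1,3-dien-1-yl)oxy]dimethylsilane
Product: 19 ethyl (2E,5S)-5-hydroxy-3-methyl-5-{4-[(2E,4R,5S)-5-[(tert-butyldimethylsilyl)oxy]-4-methylhex-2-en-1-yl]furan-2-yl}pent-2-enoate
Conditions: SiCl4 (1.1 equiv), (S,S)-bisphosphoramide catalyst (pentamethylene-linked, from N,N'-dimethyl-1,1'-binaphthyl-2,2'-diamine; 5 mol%), i-Pr2NEt (10 mol%), CH2Cl2, −78 °C; sat. aq. NaHCO3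
Reagents that add atoms: none
Why: Catalytic asymmetric vinylogous Mukaiyama aldol with Lewis-base-activated SiCl4, in which the chiral phosphoramide-bound silyl cation binds the aldehyde and exposes its Si face to the γ-carbon of the dienolate, setting the (S)-carbinol; γ-attack through the s-trans diene gives the E-trisubstituted enoate, and any Z adduct would lactonise and be separated.

Step 10
Reactants: 19 ethyl (2E,5S)-5-hydroxy-3-methyl-5-{4-[(2E,4R,5S)-5-[(tert-butyldimethylsilyl)oxy]-4-methylhex-2-en-1-yl]furan-2-yl}pent-2-enoate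
Product: 20 (2E,5S)-5-hydroxy-3-methyl-5-{4-[(2E,4R,5S)-5-[(tert-butyldimethylsilyl)oxy]-4-methylhex-2-en-1-yl]furan-2-yl}pent-2-enoic acid
Conditions: LiOH·H2O, THF/MeOH/H2O, rt; 1 M HCl to pH 4, 0 °C
Reagents that add atoms: lithium hydroxide, [Li+].[OH-]
Why: Saponification of the ethyl enoate; the E-geometry prevents lactonisation, the silyl ether and furylcarbinol tolerate hydroxide, and only mild acidification is used because furylcarbinols are acid-sensitive.

Step 11
Reactants: 20 (2E,5S)-5-hydroxy-3-methyl-5-{4-[(2E,4R,5S)-5-[(tert-butyldimethylsilyl)oxy]-4-methylhex-2-en-1-yl]furan-2-yl}pent-2-enoic acid; 21 tert-butyl 6-bromohexanoate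
Product: 22 6-(tert-butoxy)-6-oxohexyl (2E,5S)-5-hydroxy-3-methyl-5-{4-[(2E,4R,5S)-5-[(tert-butyldimethylsilyl)oxy]-4-methylhex-2-en-1-yl]furan-2-yl}pent-2-enoate
Conditions: Cs2CO3, DMF, rt
Reagents that add atoms: none
Why: SN2 O-alkylation of the caesium carboxylate by the primary bromide is selective over the secondary hydroxyl, so the carbinol needed for the ring expansion stays free without a protecting group.

Step 12
Reactants: 22 6-(tert-butoxy)-6-oxohexyl (2E,5S)-5-hydroxy-3-methyl-5-{4-[(2E,4R,5S)-5-[(tert-butyldimethylsilyl)oxy]-4-methylhex-2-en-1-yl]furan-2-yl}pent-2-enoate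
Product: 24 6-(tert-butoxy)-6-oxohexyl (2E)-4-[(2S)-6-hydroxy-5-[(2E,4R,5S)-5-[(tert-butyldimethylsilyl)oxy]-4-methylhex-2-en-1-yl]-3-oxo-3,6-dihydro-2H-pyran-2-yl]-3-methylbut-2-enoate (both C6 epimers), via Z-enedione 23 (not isolated)
Conditions: NBS (1.05 equiv), NaHCO3, THF/H2O (4:1), 0 °C; Na2S2O3 quench
Reagents that add atoms: water, O
Why: NBS delivers Br+ to the electron-rich furan at its free C5 position and water adds at C2, and the resulting 2,5-dioxygenated dihydrofuran collapses with loss of bromide to the Z-enedione 23, whose carbinol hydroxyl adds to the aldehyde carbon (former furan C5) to give the lactol. This is the Achmatowicz rearrangement of a 2-furylcarbinol, here with a 4-alkyl group that ends up on C5 of the pyranone. The one ring is closed by 6-exo-trig hemiacetalisation, forming O1–C6. The only new stereocentre is the anomeric C6, left uncontrolled because step 13 reduces it to CH2, while C2 is the former carbinol carbon, none of whose bonds is broken, so its S configuration is retained. The step needs oxidation of the furan in preference to the E-disubstituted alkene and the enoate: the furan is by far the most nucleophilic π-system, the enoate is electron-poor, the side-chain hydroxyl is silylated so it cannot take part in bromoetherification, and one equivalent of NBS at 0 °C in bicarbonate-buffered medium keeps bromohydrin formation and acid-induced lactol decomposition from competing.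

Step 13
Reactants: 24 6-(tert-butoxy)-6-oxohexyl (2E)-4-[(2S)-6-hydroxy-5-[(2E,4R,5S)-5-[(tert-butyldimethylsilyl)oxy]-4-methylhex-2-en-1-yl]-3-oxo-3,6-dihydro-2H-pyran-2-yl]-3-methylbut-2-enoate
Product: 25 6-(tert-butoxy)-6-oxohexyl (2E)-4-[(2S)-5-[(2E,4R,5S)-5-[(tert-butyldimethylsilyl)oxy]-4-methylhex-2-en-1-yl]-3-oxo-3,6-dihydro-2H-pyran-2-yl]-3-methylbut-2-enoate
Conditions: Et3SiH (5 equiv), TFA (10 equiv), CH2Cl2, −40 °C
Reagents that add atoms: none
Why: Ionic hydrogenation of the lactol, in which acid ionises the C6 hydroxyl to a conjugated oxocarbenium centre that accepts hydride from the silane at C6; the cold, brief exposure spares the tert-butyl ester, the silyl ether and C2.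

Step 14
Reactants: 25 6-(tert-butoxy)-6-oxohexyl (2E)-4-[(2S)-5-[(2E,4R,5S)-5-[(tert-butyldimethylsilyl)oxy]-4-methylhex-2-en-1-yl]-3-oxo-3,6-dihydro-2H-pyran-2-yl]-3-methylbut-2-enoate
Product: 26 the 4,5-epoxide of 25, 6-(tert-butoxy)-6-oxohexyl (2E)-4-[(4S)-1-[(2E,4R,5S)-5-[(tert-butyldimethylsilyl)oxy]-4-methylhex-2-en-1-yl]-5-oxo-3,7-dioxabicyclo[4.1.0]heptan-4-yl]-3-methylbut-2-enoate (mixture of epoxide diastereomers)
Conditions: 30% aq. H2O2 (3 equiv), NaOH (0.2 equiv), MeOH, 0 °C
Reagents that add atoms: hydrogen peroxide, OO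
Why: Weitz–Scheffer nucleophilic epoxidation, in which hydroperoxide adds only to the ring enone and not to the isolated alkene or the less electrophilic β,β-disubstituted enoate; the epoxide configuration needs no control because both new centres are erased in step 15, and the cold, base-poor medium limits enolisation at C2.

Step 15
Reactants: 26 the 4,5-epoxide of 25
Product: 27 6,7-diketothiomarinolic acid C6, 6-{[(2E)-4-[(2S)-4-hydroxy-5-[(2E,4R,5S)-5-hydroxy-4-methylhex-2-en-1-yl]-3-oxo-3,6-dihydro-2H-pyran-2-yl]-3-methylbut-2-enoyl]oxy}hexanoic acid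
Conditions: TFA/H2O (9:1), 0 °C → rt; evaporation from toluene; reversed-phase chromatography
Reagents that add atoms: none
Why: Acid-mediated isomerisation of an α,β-epoxy ketone to a diosphenol combined with global deprotection, in which aqueous acid opens the epoxide at the tertiary C5–O bond and dehydration through the C3/C4 enol places the double bond at C4=C5 with the hydroxyl on C4 without involving C2–H, while the same medium cleaves the tert-butyl ester and the silyl ether; the water present intercepts cationic character at C5 and so disfavours acyl migration.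

Compound list
1 | ethyl (3S)-3-hydroxybutanoate | CCOC(=O)C[C@H](C)O | starting material
2 | dilithium alkoxide enolate of 1 | CCOC(O[Li])=C[C@H](C)O[Li] | intermediate
3 | ethyl (2S,3S)-3-hydroxy-2-methylbutanoate | CCOC(=O)[C@@H](C)[C@H](C)O | intermediate
4 | ethyl (2S,3S)-3-[(tert-butyldimethylsilyl)oxy]-2-methylbutanoate | CCOC(=O)[C@@H](C)[C@H](C)O[Si](C)(C)C(C)(C)C | intermediate
5 | triethyl phosphonoacetate | CCOC(=O)CP(=O)(OCC)OCC | starting material
6 | (2S,3S)-3-[(tert-butyldimethylsilyl)oxy]-2-methylbutanal | O=C[C@@H](C)[C@H](C)O[Si](C)(C)C(C)(C)C | intermediate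
7 | ethyl (2E,4R,5S)-5-[(tert-butyldimethylsilyl)oxy]-4-methylhex-2-enoate | CCOC(=O)/C=C/[C@@H](C)[C@H](C)O[Si](C)(C)C(C)(C)C | intermediate
8 | (2E,4R,5S)-5-[(tert-butyldimethylsilyl)oxy]-4-methylhex-2-en-1-ol | OC/C=C/[C@@H](C)[C@H](C)O[Si](C)(C)C(C)(C)C | intermediate
9 | (2E,4R,5S)-1-bromo-5-[(tert-butyldimethylsilyl)oxy]-4-methylhex-2-ene | BrC/C=C/[C@@H](C)[C@H](C)O[Si](C)(C)C(C)(C)C | intermediate
10 | 4-bromo-2-furaldehyde | O=Cc1cc(Br)co1 | starting material
11 | 4-bromo-2-(diethoxymethyl)furan | CCOC(OCC)c1cc(Br)co1 | intermediate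
12 | [5-(diethoxymethyl)furan-3-yl]lithium | CCOC(OCC)c1cc([Li])co1 | intermediate
13 | chloro[5-(diethoxymethyl)furan-3-yl]zinc | CCOC(OCC)c1cc([Zn]Cl)co1 | intermediate
14 | 2-(diethoxymethyl)-4-[(2E,4R,5S)-5-[(tert-butyldimethylsilyl)oxy]-4-methylhex-2-en-1-yl]furan | CCOC(OCC)c1cc(C/C=C/[C@@H](C)[C@H](C)O[Si](C)(C)C(C)(C)C)co1 | intermediate
15 | 4-[(2E,4R,5S)-5-[(tert-butyldimethylsilyl)oxy]-4-methylhex-2-en-1-yl]furan-2-carbaldehyde | O=Cc1cc(C/C=C/[C@@H](C)[C@H](C)O[Si](C)(C)C(C)(C)C)co1 | intermediate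
16 | ethyl 3-methylbut-2-enoate | CCOC(=O)C=C(C)C | starting material
17 | lithium 1-ethoxy-3-methylbuta-1,3-dien-1-olate (lithium dienolate of 16) | C=C(C)C=C(OCC)O[Li] | intermediate
18 | tert-butyl[(1-ethoxy-3-methylbuta-1,3-dien-1-yl)oxy]dimethylsilane (ketene-acetal geometry unspecified) | C=C(C)C=C(OCC)O[Si](C)(C)C(C)(C)C | intermediate
19 | ethyl (2E,5S)-5-hydroxy-3-methyl-5-{4-[(2E,4R,5S)-5-[(tert-butyldimethylsilyl)oxy]-4-methylhex-2-en-1-yl]furan-2-yl}pent-2-enoate | C/C(=C\C(=O)OCC)C[C@H](O)c1cc(C/C=C/[C@@H](C)[C@H](C)O[Si](C)(C)C(C)(C)C)co1 | intermediate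
20 | (2E,5S)-5-hydroxy-3-methyl-5-{4-[(2E,4R,5S)-5-[(tert-butyldimethylsilyl)oxy]-4-methylhex-2-en-1-yl]furan-2-yl}pent-2-enoic acid | C/C(=C\C(=O)O)C[C@H](O)c1cc(C/C=C/[C@@H](C)[C@H](C)O[Si](C)(C)C(C)(C)C)co1 | intermediate
21 | tert-butyl 6-bromohexanoate | CC(C)(C)OC(=O)CCCCCBr | starting material
22 | 6-(tert-butoxy)-6-oxohexyl (2E,5S)-5-hydroxy-3-methyl-5-{4-[(2E,4R,5S)-5-[(tert-butyldimethylsilyl)oxy]-4-methylhex-2-en-1-yl]furan-2-yl}pent-2-enoate (ring-expansion precursor) | C/C(=C\C(=O)OCCCCCC(=O)OC(C)(C)C)C[C@H](O)c1cc(C/C=C/[C@@H](C)[C@H](C)O[Si](C)(C)C(C)(C)C)co1 | intermediate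
23 | 6-(tert-butoxy)-6-oxohexyl (2E,5S,7Z,10E,12R,13S)-13-[(tert-butyldimethylsilyl)oxy]-8-formyl-5-hydroxy-3,12-dimethyl-6-oxotetradeca-2,7,10-trienoate (ring-opened Z-enedione) | C/C(=C\C(=O)OCCCCCC(=O)OC(C)(C)C)C[C@H](O)C(=O)/C=C(\C=O)C/C=C/[C@@H](C)[C@H](C)O[Si](C)(C)C(C)(C)C | intermediate
24 | 6-(tert-butoxy)-6-oxohexyl (2E)-4-[(2S)-6-hydroxy-5-[(2E,4R,5S)-5-[(tert-butyldimethylsilyl)oxy]-4-methylhex-2-en-1-yl]-3-oxo-3,6-dihydro-2H-pyran-2-yl]-3-methylbut-2-enoate (C6 epimers) | C/C(=C\C(=O)OCCCCCC(=O)OC(C)(C)C)C[C@@H]1OC(O)C(C/C=C/[C@@H](C)[C@H](C)O[Si](C)(C)C(C)(C)C)=CC1=O | intermediate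
25 | 6-(tert-butoxy)-6-oxohexyl (2E)-4-[(2S)-5-[(2E,4R,5S)-5-[(tert-butyldimethylsilyl)oxy]-4-methylhex-2-en-1-yl]-3-oxo-3,6-dihydro-2H-pyran-2-yl]-3-methylbut-2-enoate | C/C(=C\C(=O)OCCCCCC(=O)OC(C)(C)C)C[C@@H]1OCC(C/C=C/[C@@H](C)[C@H](C)O[Si](C)(C)C(C)(C)C)=CC1=O | intermediate
26 | 6-(tert-butoxy)-6-oxohexyl (2E)-4-[(4S)-1-[(2E,4R,5S)-5-[(tert-butyldimethylsilyl)oxy]-4-methylhex-2-en-1-yl]-5-oxo-3,7-dioxabicyclo[4.1.0]heptan-4-yl]-3-methylbut-2-enoate (4,5-epoxide of 25, epoxide diastereomers) | C/C(=C\C(=O)OCCCCCC(=O)OC(C)(C)C)C[C@@H]1OCC2(C/C=C/[C@@H](C)[C@H](C)O[Si](C)(C)C(C)(C)C)OC2C1=O | intermediate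
27 | 6,7-diketothiomarinolic acid C6 | C/C(=C\C(=O)OCCCCCC(=O)O)C[C@@H]1OCC(C/C=C/[C@@H](C)[C@H](C)O)=C(O)C1=O | target

Total step count: 15. Longest linear sequence: 13 steps (steps 1–5, 7, 9–15, from ethyl (3S)-3-hydroxybutanoate).

Steps most likely to fail

Step 15. Under acid the epoxide may ionise at C5 and divert by acyl migration with ring contraction. The finished enol may also drift to the C2=C3 tautomer on prolonged exposure, which would erase the C2 configuration. Silyl ether cleavage may lag behind the other two events. The fallback sets out from 26 and separates isomerisation from deprotection, changing the isomerisation to an anionic addition–elimination. Cold dilute aqueous NaOH in THF opens the epoxide at C4 by hydroxide and expels the C5 oxygen by E1cB. No cation at C5 is involved, and the product is held as its enolate, which resists deprotonation at C2. Buffering to pH 5 should give the protected diosphenol 6-(tert-butoxy)-6-oxohexyl (2E)-4-[(2S)-4-hydroxy-5-[(2E,4R,5S)-5-[(tert-butyldimethylsilyl)oxy]-4-methylhex-2-en-1-yl]-3-oxo-3,6-dihydro-2H-pyran-2-yl]-3-methylbut-2-enoate F1. This can be purified and then exposed only briefly to TFA/H2O at 0 °C, which returns to the route at 27.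

Step 9. Facial selectivity may be poor with this electron-rich heteroaryl aldehyde, the catalyst antipode may have been chosen wrongly, or α-attack and Z-enoate formation may erode the yield. The fallback sets out from 15 and 18. An achiral BF3·OEt2-promoted vinylogous Mukaiyama aldol (CH2Cl2, −78 °C) gives the C5-epimeric mixture of ethyl (2E)-5-hydroxy-3-methyl-5-{4-[(2E,4R,5S)-5-[(tert-butyldimethylsilyl)oxy]-4-methylhex-2-en-1-yl]furan-2-yl}pent-2-enoate F2. Sharpless kinetic resolution of the furylcarbinol [Ti(OiPr)4, D-(−)-diisopropyl tartrate, TBHP (0.6 equiv), 4 Å sieves, CH2Cl2, −20 °C] should then consume the (5R)-epimer by oxidative ring expansion. This gives the separable by-product ethyl (2E)-4-[(2R)-6-hydroxy-5-[(2E,4R,5S)-5-[(tert-butyldimethylsilyl)oxy]-4-methylhex-2-en-1-yl]-3-oxo-3,6-dihydro-2H-pyran-2-yl]-3-methylbut-2-enoate F3 and leaves the (5S)-alcohol, returning to the route at 19. The reagent is blind to the isolated alkene because only the furylcarbinol is bound to titanium.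

Step 14. Base may enolise the pyranone during the nucleophilic epoxidation, epimerising C2 or moving the ring double bond into conjugation with the side-chain alkene through the doubly activated CH2 on C5. Conjugate addition to the β,β-disubstituted enone may also be slow enough for these to compete. The fallback sets out from 25 and avoids base altogether. Luche reduction (NaBH4, CeCl3·7H2O, MeOH, −78 °C) gives the allylic alcohol 6-(tert-butoxy)-6-oxohexyl (2E)-4-[(2S)-3-hydroxy-5-[(2E,4R,5S)-5-[(tert-butyldimethylsilyl)oxy]-4-methylhex-2-en-1-yl]-3,6-dihydro-2H-pyran-2-yl]-3-methylbut-2-enoate F4. Hydroxyl-directed epoxidation [VO(acac)2 (cat.), TBHP, CH2Cl2, 0 °C], selective for the allylic alcohol over the isolated alkene and the enoate, gives the epoxy alcohol 6-(tert-butoxy)-6-oxohexyl (2E)-4-[(4S)-5-hydroxy-1-[(2E,4R,5S)-5-[(tert-butyldimethylsilyl)oxy]-4-methylhex-2-en-1-yl]-3,7-dioxabicyclo[4.1.0]heptan-4-yl]-3-methylbut-2-enoate F5. Dess–Martin oxidation (NaHCO3, CH2Cl2) then returns to the route at 26.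

Further compounds
F1 | step 15 | 6-(tert-butoxy)-6-oxohexyl (2E)-4-[(2S)-4-hydroxy-5-[(2E,4R,5S)-5-[(tert-butyldimethylsilyl)oxy]-4-methylhex-2-en-1-yl]-3-oxo-3,6-dihydro-2H-pyran-2-yl]-3-methylbut-2-enoate | C/C(=C\C(=O)OCCCCCC(=O)OC(C)(C)C)C[C@@H]1OCC(C/C=C/[C@@H](C)[C@H](C)O[Si](C)(C)C(C)(C)C)=C(O)C1=O
F2 | step 9 | ethyl (2E)-5-hydroxy-3-methyl-5-{4-[(2E,4R,5S)-5-[(tert-butyldimethylsilyl)oxy]-4-methylhex-2-en-1-yl]furan-2-yl}pent-2-enoate (C5 epimers) | C/C(=C\C(=O)OCC)CC(O)c1cc(C/C=C/[C@@H](C)[C@H](C)O[Si](C)(C)C(C)(C)C)co1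
F3 | step 9 | ethyl (2E)-4-[(2R)-6-hydroxy-5-[(2E,4R,5S)-5-[(tert-butyldimethylsilyl)oxy]-4-methylhex-2-en-1-yl]-3-oxo-3,6-dihydro-2H-pyran-2-yl]-3-methylbut-2-enoate | C/C(=C\C(=O)OCC)C[C@H]1OC(O)C(C/C=C/[C@@H](C)[C@H](C)O[Si](C)(C)C(C)(C)C)=CC1=O
F4 | step 14 | 6-(tert-butoxy)-6-oxohexyl (2E)-4-[(2S)-3-hydroxy-5-[(2E,4R,5S)-5-[(tert-butyldimethylsilyl)oxy]-4-methylhex-2-en-1-yl]-3,6-dihydro-2H-pyran-2-yl]-3-methylbut-2-enoate | C/C(=C\C(=O)OCCCCCC(=O)OC(C)(C)C)C[C@@H]1OCC(C/C=C/[C@@H](C)[C@H](C)O[Si](C)(C)C(C)(C)C)=CC1O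
F5 | step 14 | 6-(tert-butoxy)-6-oxohexyl (2E)-4-[(4S)-5-hydroxy-1-[(2E,4R,5S)-5-[(tert-butyldimethylsilyl)oxy]-4-methylhex-2-en-1-yl]-3,7-dioxabicyclo[4.1.0]heptan-4-yl]-3-methylbut-2-enoate | C/C(=C\C(=O)OCCCCCC(=O)OC(C)(C)C)C[C@@H]1OCC2(C/C=C/[C@@H](C)[C@H](C)O[Si](C)(C)C(C)(C)C)OC2C1O
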